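Retrosynthesis: remove the two catechol allyl groups; cut the C7 prenyl group back to a C7 formyl group (two Wittig carbons); cut C5–C6 (opens ring B to a dienone carrying a 2-substituted acrolein), then C1–C8 (retro-Claisen) to an achiral aryl allyl ether; cut O9–C6, the two ring–geranyl bonds and the aryl–CO bond.
Enabling feature: ring A (C1–C2–C3–C4–C5–C9 with O2, O4, O9 and the C3 aroyl group) is a dearomatised acylphloroglucinol in which O9 lies between the geranylated carbons C1 and C5, and the C8–C7–C6 bridge is a 2-formylprenyl unit that can hang on O9 through C6.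
Forward: aromatic ring A is made first (aryllithium + nitrile, twofold C-geranylation, O9 etherification); one flask then moves the allyl unit from O9 to C1 ([3,3] shift, C1–C8) and closes ring B by Michael addition of C5 to C6; two Wittig reactions finish the prenyl group and the catechol is released last.
Stereochemistry: C1 from ligand-controlled differentiation of the enantiotopic ortho carbons in the Claisen step; C5 is forced by the tether; C7 by equilibration of the formyl group to the exo position; both geranyl E-alkenes come from geranyl bromide.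
Key step: step 8

Remark: skeleton locants of the target (C1 = bridgehead next to C8Me2, C2–C4 = acyl-dione bridge, C5 = bridgehead next to C6H2, C7 = CH, C9 = bridging ketone; O2, O4, O9 their oxygens) are used for the corresponding atoms of all precursors; the enolised acyl-dione is drawn as one of its interconverting tautomers; geranyl = (2E)-3,7-dimethylocta-2,6-dienyl; BSA = N,O-bis(trimethylsilyl)acetamide; t-Bu-box = 2,2'-(propane-2,2-diyl)bis(4-tert-butyl-4,5-dihydro-1,3-oxazole).

Step 1
Reactants: 1 phloroglucinol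
Product: 2 1,3,5-tris(methoxymethoxy)benzene
Conditions: NaH, MOMCl, DMF, 0 °C → rt
Reagents that add atoms: chloromethyl methyl ether, COCCl
Why: Williamson O-alkylation of the phenoxide with a hard α-chloro ether gives the tris-acetal, whose OMOM groups direct the later ortho-lithiation and come off with acid.

Step 2
Reactants: 3 3,4-dihydroxybenzonitrile
Product: 4 3,4-bis(allyloxy)benzonitrile
Conditions: allyl bromide, K2CO3, DMF, 60 °C
Reagents that add atoms: allyl bromide, C=CCBr
Why: Williamson etherification; aryl allyl ethers should survive acid, aqueous base, Lewis acid and ylides and are removable at the end under neutral conditions with zerovalent palladium.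

Step 3
Reactants: 2 1,3,5-tris(methoxymethoxy)benzene; 4 3,4-bis(allyloxy)benzonitrile
Product: 7 [3,4-bis(allyloxy)phenyl](2,4,6-trihydroxyphenyl)methanone, via aryllithium 5 (not isolated), via lithium ketiminate 6 (not isolated)
Conditions: n-BuLi, THF, 0 °C; then 4, −78 °C → rt; then 3 M aq. HCl, MeOH, 65 °C
Reagents that add atoms: water, O
Why: Directed ortho-metalation between two OMOM groups, addition of the aryllithium to the nitrile (stops at the ketiminate) and one acidic operation that hydrolyses the imine and the three MOM acetals; this avoids a Friedel–Crafts acylation, which the allyl ethers would not survive.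

Step 4
Reactants: 7 [3,4-bis(allyloxy)phenyl](2,4,6-trihydroxyphenyl)methanone; 8 geranyl bromide
Product: 9 [3,4-bis(allyloxy)phenyl](3,5-digeranyl-2,4,6-trihydroxyphenyl)methanone
Conditions: 8 (2.2 equiv), 10% aq. KOH, 0 °C
Reagents that add atoms: none
Why: C-alkylation (SN2, E geometry retained) of the ambident acylphloroglucinolate in water, where the oxygens are masked by hydrogen bonding; the aroyl group blocks one ring carbon, so the two geranyl groups go to the future C1 and C5.

Step 5
Reactants: 10 diethyl isopropylidenemalonate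
Product: 11 2-(propan-2-ylidene)propane-1,3-diol
Conditions: i-Bu2AlH (4.5 equiv), CH2Cl2, −78 → 0 °C; aq. potassium sodium tartrate
Reagents that add atoms: none
Why: 1,2-reduction of both ester groups of the alkylidene malonate by the electrophilic aluminium hydride, without conjugate reduction of the tetrasubstituted alkene.

Step 6
Reactants: 11 2-(propan-2-ylidene)propane-1,3-diol
Product: 12 2-(hydroxymethyl)-3-methylbut-2-enal
Conditions: activated MnO2, CH2Cl2, rt, stopped at mono-oxidation
Reagents that add atoms: none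
Why: Allylic alcohol oxidation with MnO2; after the first oxidation the remaining CH2OH sits on an electron-poor enal and should react more slowly, so the symmetrical diol can be stopped at the hydroxy enal.

Step 7
Reactants: 9 [3,4-bis(allyloxy)phenyl](3,5-digeranyl-2,4,6-trihydroxyphenyl)methanone; 12 2-(hydroxymethyl)-3-methylbut-2-enal
Product: 13 O9 (2-formyl-3-methylbut-2-enyl) ether of 9
Conditions: PPh3, DIAD, THF, 0 °C → rt
Reagents that add atoms: none
Why: Mitsunobu etherification (SN2 at the primary allylic carbon); O9–H, para to the aroyl group, is the most acidic hydroxyl and the only one not hydrogen-bonded to the ketone, so it should react in preference to the two chelated ortho hydroxyls.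

Step 8
Reactants: 13 O9 (2-formyl-3-methylbut-2-enyl) ether of 9
Product: 17 7-exo-formyl bicyclo[3.3.1]nonane trione, via bis-TMS ether 14 (not isolated), via silylated Claisen dienone 15 (not isolated), via free Claisen dienone 16 (not isolated)
Conditions: BSA (2.5 equiv), CH2Cl2, rt, then evaporation; [Cu(t-Bu-box)](SbF6)2 (10 mol %, ligand enantiomer as required for 15), CH2Cl2, −40 → 0 °C; then Et3N, MeOH, 0 °C → rt
Reagents that add atoms: none
Why: Proposed new method: the closest known reaction types are the chiral copper bis(oxazoline)-catalysed Claisen rearrangement of chelating allyl vinyl ethers and the thermal dearomative Claisen shift of phloroglucinol allyl ethers onto an alkylated ortho carbon, followed here by the known base-mediated intramolecular Michael addition of a dearomatised acylphloroglucinol to an enal; the new element is the enantiotopos-selective catalysis, argued as follows. In the silylated, Cs-symmetric ether 14 the only bidentate site left is O9 plus the formyl oxygen (six-membered chelate with divalent copper), so the metal both accelerates the [3,3] shift (equivalent to a conjugate addition of C1 to the CMe2 terminus with β-loss of O9) and places the C2-symmetric ligand next to the two enantiotopic ortho carbons C1 and C5, whose differentiation creates the C1 stereocentre and the congested C1–C8 bond of dienone 15; the ligand enantiomer that gives (R)-15 is chosen by trial. Methanolysis then frees the vinylogous acid 16, whose enolate carbon C5 adds to the CH2 terminus (C6) of the 2-substituted acrolein in a 6-endo-trig Michael closure of ring B, forming the C5–C6 bond and the second quaternary bridgehead. C5 is controlled by the tether, because the C8–C7–C6 chain on C1 can reach C5 only across its own face of ring A, and C7 is set last under thermodynamic control, the α-formyl centre equilibrating through its enol to the equatorial, exo position required by the target. The selectivities needed are C5 over the aroyl-bearing C3 as nucleophile (C3 is sterically shielded and its attack would break the acyl-dione conjugation), 1,4- over 1,2-addition to the enal (the aldol mode is reversible under the basic conditions, the Michael mode is not) and Claisen over Cope migration of the allyl unit (suppressed at the low temperature that Lewis-acid activation allows).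

Step 9
Reactants: 17 7-exo-formyl bicyclo[3.3.1]nonane trione
Product: 19 7-exo-(2-oxoethyl) bicyclo[3.3.1]nonane trione, via methyl enol ether 18 (not isolated)
Conditions: MeOCH2PPh3Cl (3.5 equiv), KN(SiMe3)2 (3.4 equiv), THF, −78 → 0 °C; then 2 M aq. HCl, THF, rt
Reagents that add atoms: (methoxymethyl)triphenylphosphonium chloride, COC[P+](c1ccccc1)(c1ccccc1)c1ccccc1.[Cl-]; water, O
Why: Wittig one-carbon homologation: the first equivalent of ylide turns the enolised acyl-dione into its inert enolate, the aldehyde is then the only accessible electrophile (C9 is shielded by two quaternary carbons), and enol-ether hydrolysis is far faster than protonation of the trisubstituted alkenes; C7 is no longer epimerisable afterwards.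

Step 10
Reactants: 19 7-exo-(2-oxoethyl) bicyclo[3.3.1]nonane trione
Product: 20 bis-O-allyl ether of the target
Conditions: i-PrPPh3I (3.5 equiv), n-BuLi (3.4 equiv), THF, −78 → 0 °C; aq. NaH2PO4 work-up
Reagents that add atoms: isopropyltriphenylphosphonium iodide, CC(C)[P+](c1ccccc1)(c1ccccc1)c1ccccc1.[I-]
Why: Wittig olefination of the unhindered CH2–CHO with the isopropylidene ylide completes the prenyl group, again with the acyl-dione protected as its enolate.

Step 11
Reactants: 20 bis-O-allyl ether of the target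
Product: 21 target CNP0178719.1
Conditions: Pd(PPh3)4 (5 mol %), morpholine (10 equiv), THF, rt, degassed; aq. NaH2PO4 work-up
Reagents that add atoms: none
Why: Zerovalent palladium ionises the two aryl allyl ethers to π-allyl complexes, which morpholine traps (Tsuji–Trost deallylation); geranyl and prenyl groups carry no leaving group and the conditions are neutral, so the acid-sensitive enol/polyene array should be untouched.

Compound list
1 | phloroglucinol (benzene-1,3,5-triol) | Oc1cc(O)cc(O)c1 | starting material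
2 | 1,3,5-tris(methoxymethoxy)benzene | COCOc1cc(OCOC)cc(OCOC)c1 | intermediate
3 | 3,4-dihydroxybenzonitrile | N#Cc1ccc(O)c(O)c1 | starting material
4 | 3,4-bis(allyloxy)benzonitrile | N#Cc1ccc(OCC=C)c(OCC=C)c1 | intermediate
5 | 2,4,6-tris(methoxymethoxy)phenyllithium | [Li]c1c(OCOC)cc(OCOC)cc1OCOC | intermediate
6 | N-lithio [3,4-bis(allyloxy)phenyl][2,4,6-tris(methoxymethoxy)phenyl]methanimine | [Li]N=C(c1ccc(OCC=C)c(OCC=C)c1)c1c(OCOC)cc(OCOC)cc1OCOC | intermediate
7 | [3,4-bis(allyloxy)phenyl](2,4,6-trihydroxyphenyl)methanone | O=C(c1ccc(OCC=C)c(OCC=C)c1)c1c(O)cc(O)cc1O | intermediate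
8 | geranyl bromide, (2E)-1-bromo-3,7-dimethylocta-2,6-diene | CC(C)=CCC/C(C)=C/CBr | starting material
9 | [3,4-bis(allyloxy)phenyl]{3,5-bis[(2E)-3,7-dimethylocta-2,6-dienyl]-2,4,6-trihydroxyphenyl}methanone | O=C(c1ccc(OCC=C)c(OCC=C)c1)c1c(O)c(C/C=C(\C)CCC=C(C)C)c(O)c(C/C=C(\C)CCC=C(C)C)c1O | intermediate
10 | diethyl isopropylidenemalonate, diethyl 2-(propan-2-ylidene)propanedioate | CCOC(=O)C(C(=O)OCC)=C(C)C | starting material
11 | 2-(propan-2-ylidene)propane-1,3-diol | CC(C)=C(CO)CO | intermediate
12 | 2-(hydroxymethyl)-3-methylbut-2-enal | CC(C)=C(CO)C=O | intermediate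
13 | 2-({4-[3,4-bis(allyloxy)benzoyl]-2,6-digeranyl-3,5-dihydroxyphenoxy}methyl)-3-methylbut-2-enal (achiral O9 ether) | O=C(c1ccc(OCC=C)c(OCC=C)c1)c1c(O)c(C/C=C(\C)CCC=C(C)C)c(OCC(C=O)=C(C)C)c(C/C=C(\C)CCC=C(C)C)c1O | intermediate
14 | bis(trimethylsilyl) ether of 13 at the two hydroxyls ortho to the aroyl group | O=C(c1ccc(OCC=C)c(OCC=C)c1)c1c(O[Si](C)(C)C)c(C/C=C(\C)CCC=C(C)C)c(OCC(C=O)=C(C)C)c(C/C=C(\C)CCC=C(C)C)c1O[Si](C)(C)C | intermediate
15 | (6R)-4-[3,4-bis(allyloxy)benzoyl]-6-(3-formyl-2-methylbut-3-en-2-yl)-2,6-digeranyl-3,5-bis(trimethylsilyloxy)cyclohexa-2,4-dien-1-one (quaternary carbon = skeleton C1) | O=C1C(C/C=C(\C)CCC=C(C)C)=C(O[Si](C)(C)C)C(C(=O)c2ccc(OCC=C)c(OCC=C)c2)=C(O[Si](C)(C)C)[C@@]1(C/C=C(\C)CCC=C(C)C)C(C)(C)C(=C)C=O | intermediate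
16 | (6R)-4-[3,4-bis(allyloxy)benzoyl]-6-(3-formyl-2-methylbut-3-en-2-yl)-2,6-digeranyl-3,5-dihydroxycyclohexa-2,4-dien-1-one | O=C1C(C/C=C(\C)CCC=C(C)C)=C(O)C(C(=O)c2ccc(OCC=C)c(OCC=C)c2)=C(O)[C@@]1(C/C=C(\C)CCC=C(C)C)C(C)(C)C(=C)C=O | intermediate
17 | (1S,5S,7R)-3-[3,4-bis(allyloxy)benzoyl]-1,5-digeranyl-4-hydroxy-8,8-dimethyl-2,9-dioxobicyclo[3.3.1]non-3-ene-7-carbaldehyde (formyl exo, anti to the C2–C4 bridge) | CC(C)=CCC/C(C)=C/C[C@]12C[C@@H](C=O)C(C)(C)[C@](C/C=C(\C)CCC=C(C)C)(C(=O)C(C(=O)c3ccc(OCC=C)c(OCC=C)c3)=C1O)C2=O | intermediate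
18 | (1S,5S,7S)-3-[3,4-bis(allyloxy)benzoyl]-1,5-digeranyl-4-hydroxy-7-(2-methoxyethenyl)-8,8-dimethylbicyclo[3.3.1]non-3-ene-2,9-dione (E/Z mixture at the enol ether, 7-exo) | CC(C)=CCC/C(C)=C/C[C@]12C[C@@H](C=COC)C(C)(C)[C@](C/C=C(\C)CCC=C(C)C)(C(=O)C(C(=O)c3ccc(OCC=C)c(OCC=C)c3)=C1O)C2=O | intermediate
19 | (1S,5S,7S)-3-[3,4-bis(allyloxy)benzoyl]-1,5-digeranyl-4-hydroxy-8,8-dimethyl-7-(2-oxoethyl)bicyclo[3.3.1]non-3-ene-2,9-dione (7-exo) | CC(C)=CCC/C(C)=C/C[C@]12C[C@@H](CC=O)C(C)(C)[C@](C/C=C(\C)CCC=C(C)C)(C(=O)C(C(=O)c3ccc(OCC=C)c(OCC=C)c3)=C1O)C2=O | intermediate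
20 | (1S,5S,7R)-3-[3,4-bis(allyloxy)benzoyl]-1,5-digeranyl-4-hydroxy-8,8-dimethyl-7-(3-methylbut-2-enyl)bicyclo[3.3.1]non-3-ene-2,9-dione | CC(C)=CCC/C(C)=C/C[C@]12C[C@@H](CC=C(C)C)C(C)(C)[C@](C/C=C(\C)CCC=C(C)C)(C(=O)C(C(=O)c3ccc(OCC=C)c(OCC=C)c3)=C1O)C2=O | intermediate
21 | (1S,5S,7R)-3-(3,4-dihydroxybenzoyl)-1,5-bis[(2E)-3,7-dimethylocta-2,6-dienyl]-4-hydroxy-8,8-dimethyl-7-(3-methylbut-2-enyl)bicyclo[3.3.1]non-3-ene-2,9-dione (prenyl exo) | CC(C)=CCC/C(C)=C/C[C@]12C[C@@H](CC=C(C)C)C(C)(C)[C@](C/C=C(\C)CCC=C(C)C)(C(=O)C(C(=O)c3ccc(O)c(O)c3)=C1O)C2=O | target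

Total step count: 11. Longest linear sequence: 8 steps (steps 1, 3, 4, 7, 8, 9, 10, 11 from phloroglucinol).

Steps most likely to fail

Step 8. The risk is insufficient discrimination between the two enantiotopic ortho carbons: weak or non-selective catalyst binding, or an uncatalysed background rearrangement, would give low enantiomeric purity. The fallback uses known chemistry and sets out from 13. Heating 13 without catalyst (toluene, 110 °C) should give the racemic Claisen dienone F1 by the ordinary aromatic Claisen shift onto the geranylated ortho carbon. Et3N in MeOH then closes ring B and equilibrates C7 to give the racemic bicyclic aldehyde F2. Condensation of F2 with (1S,2S)-N,N'-dimethyl-1,2-diphenylethane-1,2-diamine (MgSO4, CH2Cl2) gives two diastereomeric imidazolidines, the imidazolidine of 17 F3 and the imidazolidine of ent-17 F4, which are separated by chromatography. Mild aqueous acid (citric acid, THF) releases the aldehyde from F3, and the route is rejoined at 17.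

Step 7. The risk is loss of chemo- and site-selectivity in the Mitsunobu coupling: conjugate or SN2′ attack on the hydroxy enal, its decomposition by the betaine, or etherification at an ortho hydroxyl. The fallback sets out from 9 and uses diol 11 in place of 12. Mitsunobu coupling of 9 with an excess of the symmetrical diol gives the hydroxy ether F5, in which no enal is present during etherification. Oxidation of the allylic alcohol of F5 with activated MnO2 (CH2Cl2, rt) then installs the aldehyde, and the route is rejoined at 13.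

Step 9. The risk is deprotonation of the hindered, α-branched aldehyde by the basic ylide in place of addition, or acid-induced cyclisation of a geranyl group onto the enol during enol-ether hydrolysis. The fallback sets out from 17 and builds the prenyl group by C–C coupling instead of two olefinations. NaBH4 (MeOH/THF, −20 °C) reduces only the aldehyde to the primary alcohol F6. Iodine, PPh3 and imidazole (CH2Cl2, 0 °C) give the primary iodide F7. Coupling of F7 with excess 2-methylprop-1-enylmagnesium bromide and catalytic Li2CuCl4 (THF, −20 → 0 °C; the first equivalent forms the inert enolate) gives the prenyl compound, and the route is rejoined at 20.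

Further compounds
F1 | step 8 | racemic 4-[3,4-bis(allyloxy)benzoyl]-6-(3-formyl-2-methylbut-3-en-2-yl)-2,6-digeranyl-3,5-dihydroxycyclohexa-2,4-dien-1-one | O=C1C(C/C=C(\C)CCC=C(C)C)=C(O)C(C(=O)c2ccc(OCC=C)c(OCC=C)c2)=C(O)C1(C/C=C(\C)CCC=C(C)C)C(C)(C)C(=C)C=O
F2 | step 8 | racemic bicyclic aldehyde (17 and its mirror image, 7-exo) | CC(C)=CCC/C(C)=C/C[C@]12C[C@@H](C=O)C(C)(C)[C@](C/C=C(\C)CCC=C(C)C)(C(=O)C(C(=O)c3ccc(OCC=C)c(OCC=C)c3)=C1O)C2=O.CC(C)=CCC/C(C)=C/C[C@@]12C[C@H](C=O)C(C)(C)[C@@](C/C=C(\C)CCC=C(C)C)(C(=O)C(C(=O)c3ccc(OCC=C)c(OCC=C)c3)=C1O)C2=O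
F3 | step 8 | imidazolidine of 17 with (1S,2S)-N,N'-dimethyl-1,2-diphenylethane-1,2-diamine | CC(C)=CCC/C(C)=C/C[C@]12C[C@@H](C4N(C)[C@@H](c5ccccc5)[C@H](c5ccccc5)N4C)C(C)(C)[C@](C/C=C(\C)CCC=C(C)C)(C(=O)C(C(=O)c3ccc(OCC=C)c(OCC=C)c3)=C1O)C2=O
F4 | step 8 | imidazolidine of ent-17 with (1S,2S)-N,N'-dimethyl-1,2-diphenylethane-1,2-diamine | CC(C)=CCC/C(C)=C/C[C@@]12C[C@H](C4N(C)[C@@H](c5ccccc5)[C@H](c5ccccc5)N4C)C(C)(C)[C@@](C/C=C(\C)CCC=C(C)C)(C(=O)C(C(=O)c3ccc(OCC=C)c(OCC=C)c3)=C1O)C2=O
F5 | step 7 | 2-({4-[3,4-bis(allyloxy)benzoyl]-2,6-digeranyl-3,5-dihydroxyphenoxy}methyl)-3-methylbut-2-en-1-ol | O=C(c1ccc(OCC=C)c(OCC=C)c1)c1c(O)c(C/C=C(\C)CCC=C(C)C)c(OCC(CO)=C(C)C)c(C/C=C(\C)CCC=C(C)C)c1O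
F6 | step 9 | (1S,5S,7R)-3-[3,4-bis(allyloxy)benzoyl]-1,5-digeranyl-4-hydroxy-7-(hydroxymethyl)-8,8-dimethylbicyclo[3.3.1]non-3-ene-2,9-dione (7-exo) | CC(C)=CCC/C(C)=C/C[C@]12C[C@@H](CO)C(C)(C)[C@](C/C=C(\C)CCC=C(C)C)(C(=O)C(C(=O)c3ccc(OCC=C)c(OCC=C)c3)=C1O)C2=O
F7 | step 9 | (1S,5S,7R)-3-[3,4-bis(allyloxy)benzoyl]-1,5-digeranyl-4-hydroxy-7-(iodomethyl)-8,8-dimethylbicyclo[3.3.1]non-3-ene-2,9-dione (7-exo) | CC(C)=CCC/C(C)=C/C[C@]12C[C@@H](CI)C(C)(C)[C@](C/C=C(\C)CCC=C(C)C)(C(=O)C(C(=O)c3ccc(OCC=C)c(OCC=C)c3)=C1O)C2=O
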